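## Structural features

Monotesone A is a flavanone. Ring A is phloroglucinol-derived, with free hydroxyls at C5 and C7, and is fused through C4a and C8a to the dihydropyranone ring C (O1, C2, C3, C4 carbonyl). C2 carries ring B, a catechol with a prenylated 4'-oxygen and a free 3'-hydroxyl. C2 (S) is the only stereocentre: it is benzylic, bonded to O1, one methylene away from the carbonyl, and has no neighbouring stereocentre to relay from. Its configuration is fragile, because base removes H-3 and expels the O1 phenoxide (retro-oxa-Michael opening to the 2'-hydroxychalcone), and reclosure is unselective. The prenyl aryl ether does not tolerate hydrogenation, electrophilic oxidants, strong acids or prolonged heating, which rules out benzyl and methyl ethers as phenol protection. Only one of four phenolic oxygens is alkylated, and that distinction is easy only on the ring B aldehyde, where the 4-hydroxyl is the most acidic. The real difficulty is to create C2 enantioselectively without a directing group and to carry it to the end without base. The key step uses the fact that C4a–C8a–O1–C2 becomes a cationic 2-oxadiene once C2 is an oxocarbenium carbon stabilised by ring B; that C4a lies between two oxygen-bearing carbons of a symmetrical ring A and is strongly nucleophilic; and that the C4 oxygen can arrive with the C3–C4 unit.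

## Logic of the disconnections

**16 ⇒ 15.** The three O–Si bonds at O5, O7 and O3' are the last to be made in the retrosynthetic sense; no skeletal bond is cut. The phenols would interfere with every cationic and oxidative operation and make the flavanone base-labile, so they stay masked to the end. 15 has no acidic proton and the prenyl ether is its only unmasked oxygen substituent. The forward step must free three phenols without exposing the enolisable ketone to a basic phenoxide or to basic fluoride, or C2 is lost through opening of O1–C2.

**15 ⇒ 14 ⇒ 13.** The C4 carbonyl is traced to the secondary alcohol of 14 and then to the ethyl ether of 13; only the C4–O bond is exchanged. A carbonyl at C4 would deactivate ring A in a cationic ring closure, whereas an ether oxygen at C4 is exactly what an enol ether delivers. The gain is that the C4 stereocentre of 13 and 14 is disposable and needs no control. The demand is a solvolysis of the C4 ether that does not lose H-3 from the benzylic cation, and an oxidation that is neither acidic nor basic.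

**13 ⇒ 9 + 10.** Ring C is cut at C2–C3 and C4–C4a. This separates the two-carbon unit 10 from 9, in which rings A and B are joined only through O1 and the acetal carbon that becomes C2. One ring, two skeletal bonds and the only permanent stereocentre are traced to an acyclic racemate whose own stereocentre vanishes in the planar cation 11. The forward step must ionise 9 by loss of the methoxy group, add 10 to one face of C2 of 11 under control of the counter-anion, and close 12 onto ring A faster than 12 adds more 10.

**9 ⇒ 5 + 7 (through 8).** The O1–C2 bond between the ring A oxygen and the acetal carbon is cut. It is the only link between the two aromatic halves, so the cut gives two blocks of similar size: 7 as the oxygen nucleophile and 8 (from 5) as the electrophile. The forward step must alkylate an electron-rich phenol on oxygen and not on carbon, under base so that acid-labile 9 survives.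

**5 ⇒ 4 ⇒ 3 ⇒ 1 + 2.** The acetal C–O bonds, the O3–Si bond and the O4–prenyl bond are removed in turn. The prenyl group goes on first because in 1 the oxygen that must carry it is the more acidic of the two phenols. The demand is mono-alkylation with regiocontrol by acidity alone.

**7 ⇒ 6.** Two O–Si bonds are cut. 6 is threefold symmetric, so any two hydroxyls may be silylated; the demand is to stop at the bis-ether.

## Other disconnections considered

**Alternative 1:** The cut removes C3 from ring C (C2–C3 and C3–C4). The precursor is the racemic 2-arylbenzofuran-3-one A1, which already holds O1, C2 and the ketone carbon on ring A; the missing carbon comes from ethyl diazoacetate A2.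
- Forward key step: a chiral Lewis acid (Sc(OTf)3 with a chiral N,N'-dioxide ligand) would activate the ketone of A1. The diazo carbon would add to it and C2 would shift to the new carbon with retention as dinitrogen leaves, giving the 2,3-trans keto ester A3. H-2 of A1 is acidic, so its enantiomers interconvert through the enol and one can be drained (dynamic kinetic resolution).
- In favour: asymmetric Lewis acid-catalysed homologation of ketones with diazo esters is an established reaction class, so on precedent this key step is better founded than the chosen one. C4 is a carbonyl from the start, so no hydrolysis and oxidation follow, which is also better. No strong Brønsted acid meets the prenyl ether.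
- Against: either C2 or the ring A carbon can migrate, and only the first gives a flavanone. A1 is easily autoxidised and not short to make, since hydrogenation of an aurone is barred by the prenyl alkene. A3 must still lose its ester group (Krapcho dealkoxycarbonylation or hydrolysis and decarboxylation, with heat) and three acetates, while its doubly activated H-3 invites β-elimination of the O1 phenoxide, the process that racemises C2.
- Comparison: on structure the plans are equal, since both make C2 stereoconvergently from a racemate and both make a second stereocentre that is discarded. On mechanism the alternative selects between interconverting enantiomers in a 1,2-shift and the chosen plan selects a face of the planar cation 11; the former is better documented. On step economy the alternative is not shorter, and its end game is harsher on C2 and on the prenyl ether.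

**Alternative 2:** Ring A is cut at C4a–C5 and C8–C8a. Ring C with its stereocentre becomes the enantiopure bromo-dihydropyranone A4, and C5–C8 become Chan's diene A5.
- Forward key step: the CH2 terminus of A5 would bond to C8a (the β-carbon of the bromo-enone) and the ketene acetal carbon to C4a. Loss of hydrogen bromide, methanol and the silyl groups would aromatise the new ring to A6, one desilylation from 16. A4 would come from aldehyde 4 by a catalytic asymmetric hetero-Diels–Alder reaction with a siloxy diene, followed by α-bromination.
- In favour: C2 is set by a well-established catalytic asymmetric reaction of an aromatic aldehyde, a better-founded origin of the stereocentre than the chosen key step. Ring A appears with free hydroxyls and C4 as a ketone, so ring A protection, the statistical silylation of step 4 and the redox adjustment of steps 7 and 8 all disappear. At about six steps it is the better plan on step economy.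
- Against: C8a of A4 is the β-carbon of a vinylogous ester and a weak acceptor. Once it is sp3, O1 sits β to an enolate and can be expelled, which opens ring C. The aromatisation needs base or acid on a 5,7-dihydroxyflavanone whose C2 is base-labile, and Lewis acids that activate such dienes endanger the silyl and prenyl ethers.
- Comparison: on structure the alternative builds ring A last, whereas the chosen plan builds ring C last onto an intact ring A. On mechanism it separates a known stereo-determining event from an uncertain annulation, whereas the chosen plan puts both into one cationic step. It would be about three steps shorter; it was set aside only because ring construction on a β-oxygenated enone with the O1–C8a bond preserved is the less secure annulation.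

**Alternative 3:** Ring C is cut at O1–C2 and C3–C4, the reverse polarity of the chosen cut. Ring A carries the electrophilic carbon C4 as the salicylaldehyde dimethyl acetal A7, and ring B supplies C2 and C3 as the styrene A9.
- Forward key step: a BINOL-derived chiral phosphoric acid would expel methanol from A7 to give the methoxy-substituted ortho-quinone methide A8, hydrogen-bonded to the catalyst through its ring oxygen. A9 would add across it (C3–C4 first, then O1–C2) to give the 2,4-cis 4-methoxyflavan A10.
- In favour: phosphoric acid-catalysed [4+2] additions of ortho-quinone methides to styrenes are an established route to 2-arylchromans, so the precedent is better. The ionisation is unambiguous because both acetal oxygens of A7 are methoxy groups, a clear advantage over 9. The catalyst has a defined hydrogen-bond contact with the oxygen that becomes O1, which 11 lacks. The ring A aldehyde can be bis-silylated without statistics, since the hydroxyl chelated to the formyl group reacts last. A10 has the oxidation state of 13, so the end game is equal.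
- Against: the prenyl alkene would compete with the styrene as the 2π partner, hence the benzyl ether in A9. That costs a debenzylation (hydrogenolysis also attacks the benzylic C2–O1 and C4–O bonds of a flavan) and a late prenylation of the 4'-hydroxyl under base beside a silyl ether that can migrate between the catechol oxygens. An electron-rich styrene dimerises and polymerises under acid. C2 is fixed only in the second bond-forming event, at a benzylic cation that may have left the catalyst.
- Comparison: on structure it closes the same ring through the other two bonds. On mechanism both are stepwise cationic [4+2] processes under a chiral anion, and the alternative has the better-anchored ion pair. It is two to three steps longer and moves the prenyl group, the distinguishing feature of 16, to a late and unsafe position.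

Key step: step 6

Remarks on the chemistry:
- TBS = tert-butyldimethylsilyl; prenyl = 3-methylbut-2-enyl. IDPi = a C2-symmetric imidodiphosphorimidate Brønsted acid built from two 3,3'-diaryl-BINOL units with N-triflyl groups.
- The sense of induction of the chiral acid cannot be predicted with confidence; it is assumed that a first screen identifies the catalyst enantiomer that leads to 2S, and that enantiomer is meant wherever the catalyst is named.
- The descriptors 2S,4S of 13 denote the 2,4-cis isomer. Any C4 epimer or 4-methoxy congener of 13 (exchange with liberated methanol) converges on 14 in step 7.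

## Route

Step 1
Reactants: 1 3,4-dihydroxybenzaldehyde; 2 prenyl bromide (1-bromo-3-methylbut-2-ene)
Product: 3 3-hydroxy-4-(3-methylbut-2-enyloxy)benzaldehyde
Conditions: NaHCO3, DMF, 40 °C
Reagents that add atoms: none
Why: Williamson ether synthesis; the 4-hydroxyl, para to the formyl group, is the more acidic phenol and the only one ionised by the weak base, so one equivalent of 2 should alkylate O4 selectively.

Step 2
Reactants: 3 3-hydroxy-4-(3-methylbut-2-enyloxy)benzaldehyde
Product: 4 3-(tert-butyldimethylsilyloxy)-4-(3-methylbut-2-enyloxy)benzaldehyde
Conditions: TBSCl, imidazole, DMF, 0 °C to rt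
Reagents that add atoms: tert-butyldimethylsilyl chloride (TBSCl), CC(C)(C)[Si](C)(C)Cl
Why: Imidazole-promoted silylation of a phenol; the silyl ether removes the last acidic proton of ring B and can later be cleaved by fluoride without touching the prenyl ether.

Step 3
Reactants: 4 3-(tert-butyldimethylsilyloxy)-4-(3-methylbut-2-enyloxy)benzaldehyde
Product: 5 3-(tert-butyldimethylsilyloxy)-4-(3-methylbut-2-enyloxy)benzaldehyde dimethyl acetal
Conditions: HC(OMe)3, PPTS (cat.), MeOH, rt; Et3N quench
Reagents that add atoms: trimethyl orthoformate, COC(OC)OC; methanol, CO
Why: Acid-catalysed acetalisation driven by the orthoformate as water scavenger; the mild pyridinium acid should leave the aryl silyl ether and the prenyl ether intact.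

Step 4
Reactants: 6 phloroglucinol (benzene-1,3,5-triol)
Product: 7 3,5-bis(tert-butyldimethylsilyloxy)phenol
Conditions: TBSCl (2 equiv), imidazole, DMF, 0 °C
Reagents that add atoms: tert-butyldimethylsilyl chloride (TBSCl), CC(C)(C)[Si](C)(C)Cl
Why: Imidazole-promoted silylation of a symmetrical triol; with two equivalents the bis-ether should be the main component of a statistical mixture and is separated by chromatography, the mono- and tris-ethers being recyclable.

Step 5
Reactants: 5 3-(tert-butyldimethylsilyloxy)-4-(3-methylbut-2-enyloxy)benzaldehyde dimethyl acetal; 7 3,5-bis(tert-butyldimethylsilyloxy)phenol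
Product: 9 racemic 1-{methoxy[3-(tert-butyldimethylsilyloxy)-4-(3-methylbut-2-enyloxy)phenyl]methoxy}-3,5-bis(tert-butyldimethylsilyloxy)benzene, via racemic α-chloro ether 8 (not isolated)
Conditions: AcCl (0.98 equiv), ZnBr2 (cat.), PhMe, rt; then 7, iPr2NEt, 0 °C to rt; chromatography on Et3N-deactivated silica
Reagents that add atoms: none
Why: Acetal–acyl chloride exchange gives 8 and methyl acetate without free HCl, and 7 is then O-alkylated by the ionisable chloro ether (Williamson-type etherification of SN1 character) while the amine takes up HCl; the acetal stereocentre forms without control, which is immaterial because it is erased on ionisation.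

Step 6
Reactants: 9 racemic 1-{methoxy[3-(tert-butyldimethylsilyloxy)-4-(3-methylbut-2-enyloxy)phenyl]methoxy}-3,5-bis(tert-butyldimethylsilyloxy)benzene; 10 ethyl vinyl ether
Product: 13 (2S,4S)-4-ethoxy-4'-(3-methylbut-2-enyloxy)-5,7,3'-tris(tert-butyldimethylsilyloxy)flavan (2,4-cis), via aryl oxocarbenium ion 11 (not isolated), via ethoxycarbenium ion 12 (not isolated)
Conditions: chiral IDPi acid (5 mol%), 5 Å MS, PhMe, −78 °C; 10 (3 equiv) added slowly; Et3N quench
Reagents that add atoms: none
Why: Proposed new method: the acid protonates the more basic methoxy oxygen of 9 and methanol departs, so both enantiomers of 9 give the same planar aryl oxocarbenium ion 11 as a contact ion pair with the chiral imidodiphosphorimidate anion; the closest known reaction types are the Lewis acid-promoted oxa-Povarov reaction of aryl oxocarbenium ions with alkenes and counteranion-directed additions of π-nucleophiles to oxocarbenium ions. Enol ether 10 attacks C2 of 11 on the face left open by the confined anion, which is the only source of asymmetry and sets C2 as S, and this gives the ethoxy-stabilised C4 cation 12. Ring C then closes by a six-membered Friedel–Crafts alkylation (6-exo-trig with respect to the C4=O+ bond, overall a stepwise formal [4+2]) in which the ring A carbon between O1 and a silyloxy group attacks C4, and loss of the proton returns the acid. C4 is set by the substrate in this closure: a chair-like transition state with the C2 aryl and the ethoxy group both pseudo-equatorial should give the 2,4-cis isomer, but C4 later becomes the carbonyl carbon, so its configuration is of no consequence. The step needs loss of methanol and not of the phenol, attack by 10 in preference to the prenyl alkene and to ring A of a second molecule, and closure of 12 in preference to addition of more 10; these are favoured respectively by the basicity of the methoxy oxygen together with the ring B donor that stabilises 11, by the far higher nucleophilicity of an enol ether used in excess, and by the intramolecular reach of a doubly activated arene carbon at low enol ether concentration. Ring A is symmetrical, so both ortho carbons are equivalent and no regioisomer can form; the sieves take up the methanol.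

Step 7
Reactants: 13 (2S,4S)-4-ethoxy-4'-(3-methylbut-2-enyloxy)-5,7,3'-tris(tert-butyldimethylsilyloxy)flavan
Product: 14 (2S)-4'-(3-methylbut-2-enyloxy)-5,7,3'-tris(tert-butyldimethylsilyloxy)flavan-4-ol (mixture of C4 epimers)
Conditions: TsOH·H2O (cat.), THF–H2O (4:1), 0 °C
Reagents that add atoms: water, O
Why: SN1 solvolysis of a benzylic ether whose cation is stabilised by three ortho/para oxygens of ring A, with water in large excess as the trap; C2 is not involved, and both C4 epimers are acceptable.

Step 8
Reactants: 14 (2S)-4'-(3-methylbut-2-enyloxy)-5,7,3'-tris(tert-butyldimethylsilyloxy)flavan-4-ol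
Product: 15 (2S)-4'-(3-methylbut-2-enyloxy)-5,7,3'-tris(tert-butyldimethylsilyloxy)flavanone
Conditions: Dess–Martin periodinane, NaHCO3, CH2Cl2, 0 °C to rt
Reagents that add atoms: none
Why: Dess–Martin oxidation of a secondary benzylic alcohol, in which both C4 epimers converge on one ketone; the bicarbonate buffer keeps the liberated acetic acid from ionising the alcohol, and the neutral conditions leave C2 and the prenyl alkene untouched.

Step 9
Reactants: 15 (2S)-4'-(3-methylbut-2-enyloxy)-5,7,3'-tris(tert-butyldimethylsilyloxy)flavanone
Product: 16 Monotesone A, (2S)-5,7,3'-trihydroxy-4'-(3-methylbut-2-enyloxy)flavanone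
Conditions: Bu4NF, AcOH, THF, 0 °C
Reagents that add atoms: none
Why: Fluoride-mediated cleavage of aryl silyl ethers; acetic acid protonates each phenoxide as it forms, so the base-induced opening of ring C (retro-oxa-Michael) that would racemise C2 is avoided, and the prenyl ether is inert to fluoride.

## Compound list

1 | 3,4-dihydroxybenzaldehyde | O=Cc1ccc(O)c(O)c1 | starting material
2 | prenyl bromide (1-bromo-3-methylbut-2-ene) | CC(C)=CCBr | starting material
3 | 3-hydroxy-4-(3-methylbut-2-enyloxy)benzaldehyde | CC(C)=CCOc1ccc(C=O)cc1O | intermediate
4 | 3-(tert-butyldimethylsilyloxy)-4-(3-methylbut-2-enyloxy)benzaldehyde | CC(C)=CCOc1ccc(C=O)cc1O[Si](C)(C)C(C)(C)C | intermediate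
5 | dimethyl acetal of 4 | COC(OC)c1ccc(OCC=C(C)C)c(O[Si](C)(C)C(C)(C)C)c1 | intermediate
6 | phloroglucinol | Oc1cc(O)cc(O)c1 | starting material
7 | 3,5-bis(tert-butyldimethylsilyloxy)phenol | Oc1cc(O[Si](C)(C)C(C)(C)C)cc(O[Si](C)(C)C(C)(C)C)c1 | intermediate
8 | racemic 1-[chloro(methoxy)methyl]-3-(tert-butyldimethylsilyloxy)-4-(3-methylbut-2-enyloxy)benzene (not isolated) | COC(Cl)c1ccc(OCC=C(C)C)c(O[Si](C)(C)C(C)(C)C)c1 | intermediate
9 | racemic 1-{methoxy[3-(tert-butyldimethylsilyloxy)-4-(3-methylbut-2-enyloxy)phenyl]methoxy}-3,5-bis(tert-butyldimethylsilyloxy)benzene | COC(Oc1cc(O[Si](C)(C)C(C)(C)C)cc(O[Si](C)(C)C(C)(C)C)c1)c1ccc(OCC=C(C)C)c(O[Si](C)(C)C(C)(C)C)c1 | intermediate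
10 | ethyl vinyl ether | C=COCC | starting material
11 | aryl oxocarbenium ion, [3,5-bis(TBS-oxy)phenyl]oxonium ylidene of the ring B benzylidene, paired with the chiral anion (not isolated) | CC(C)=CCOc1ccc(C=[O+]c2cc(O[Si](C)(C)C(C)(C)C)cc(O[Si](C)(C)C(C)(C)C)c2)cc1O[Si](C)(C)C(C)(C)C | intermediate
12 | (S)-3-aryl-3-aryloxypropylidene(ethyl)oxonium ion, the C4 cation (not isolated) | CC[O+]=CC[C@H](Oc1cc(O[Si](C)(C)C(C)(C)C)cc(O[Si](C)(C)C(C)(C)C)c1)c1ccc(OCC=C(C)C)c(O[Si](C)(C)C(C)(C)C)c1 | intermediate
13 | (2S,4S)-4-ethoxy-4'-(3-methylbut-2-enyloxy)-5,7,3'-tris(tert-butyldimethylsilyloxy)flavan (2,4-cis) | CC(C)=CCOc1ccc([C@@H]2C[C@H](OCC)c3c(O[Si](C)(C)C(C)(C)C)cc(O[Si](C)(C)C(C)(C)C)cc3O2)cc1O[Si](C)(C)C(C)(C)C | intermediate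
14 | (2S)-4'-(3-methylbut-2-enyloxy)-5,7,3'-tris(tert-butyldimethylsilyloxy)flavan-4-ol, C4 epimers | CC(C)=CCOc1ccc([C@@H]2CC(O)c3c(O[Si](C)(C)C(C)(C)C)cc(O[Si](C)(C)C(C)(C)C)cc3O2)cc1O[Si](C)(C)C(C)(C)C | intermediate
15 | (2S)-4'-(3-methylbut-2-enyloxy)-5,7,3'-tris(tert-butyldimethylsilyloxy)flavanone | CC(C)=CCOc1ccc([C@@H]2CC(=O)c3c(O[Si](C)(C)C(C)(C)C)cc(O[Si](C)(C)C(C)(C)C)cc3O2)cc1O[Si](C)(C)C(C)(C)C | intermediate
16 | Monotesone A | CC(C)=CCOc1ccc([C@@H]2CC(=O)c3c(O)cc(O)cc3O2)cc1O | target

## Step count and least certain steps

Total: 9 steps. Longest linear sequence: 8 steps (steps 1, 2, 3, 5, 6, 7, 8, 9, from 1); the ring A branch (step 4) joins at step 5.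

**Step 6 (key step).** Three processes may defeat it.
- Ionisation in the wrong sense, with departure of the ring A aryloxy group instead of the methoxy group. The aryloxy group is the better leaving group and a methoxy-stabilised cation is the more stable one, even though the methoxy oxygen is the more basic site.
- Insufficient face discrimination at C2, because 11 offers the anion no hydrogen-bond contact and ion pairing alone must do the work.
- Acid-induced oligomerisation of the enol ether, or protonation of the prenyl alkene by the strong acid.

Fallback (known chemistry), setting out from 9: the annulation with 10 is run without enantiocontrol using SnCl4 in CH2Cl2 at −78 °C, the Lewis acid form of the oxa-Povarov reaction, in which the oxophilic metal binds the more basic methoxy oxygen. This should give racemic 2,4-cis-4-ethoxy-4'-(3-methylbut-2-enyloxy)-5,7,3'-tris(tert-butyldimethylsilyloxy)flavan F1. The conditions of steps 7 and 8 then give the racemic flavan-4-ol F2 and the racemic flavanone F3. A kinetic resolution by Noyori–Ikariya asymmetric transfer hydrogenation, RuCl(p-cymene)[(R,R)-TsDPEN] with HCO2H/Et3N, should reduce the 2R enantiomer to the (2R,4R)-cis-flavan-4-ol F4 and leave the 2S ketone, which is 15, where the route is rejoined. C2 is then selected after the ring is made instead of being induced while it forms, at the price of the 2R half of the material.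

**Step 5.** The chloro ether 8 is a p-alkoxybenzylic α-chloro ether and close to an ion pair. It may alkylate the electron-rich ring of 7 on carbon, condense with itself or hydrolyse, and the mixed acetal may decompose on acidic silica.

Fallback, setting out from 4 (so 5 is not needed): pivaloyl chloride with catalytic ZnCl2 should add across the formyl group to give chloro[3-(tert-butyldimethylsilyloxy)-4-(3-methylbut-2-enyloxy)phenyl]methyl pivalate F5. It is less ionisable than 8 because an acyloxy group is a poorer donor, and the hindered ester resists acyl transfer. F5 alkylates 7 under the same amine base to give the racemic O-aryl O-pivaloyl acetal F6. F6 would replace 9 in step 6, lose pivalic acid, pass through the same cation 11 and come back to the route at 13. A carboxylate leaves unambiguously in preference to the aryloxy group, so this variant also answers the ionisation problem of step 6.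

**Step 7.** The benzylic C4 cation is long-lived. It may lose H-3 to give the flav-3-ene, or be captured by ring A of a second molecule (oligomerisation); partial loss of silyl groups is also possible.

Fallback, setting out from 13 and arriving directly at 15: oxidative cleavage of the benzylic ether with DDQ (1 equiv) in CH2Cl2–pH 7 buffer at 0 °C, the reaction type used to remove electron-rich benzyl ethers. Hydride abstraction at C4, the most electron-rich benzylic C–H, gives the ethoxy-oxocarbenium ion; water adds and the hemiketal collapses to the ketone. Elimination from this ion gives an enol ether that hydrolyses to the same ketone. This avoids the oxygen-free C4 cation and saves a step, but it exposes the prenyl ether and C2–H to the oxidant, so it is held in reserve. No new compound is made.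

**Step 4.** Silylation of three equivalent hydroxyls may be unselective, and the mixture may be hard to separate on scale.

Fallback, setting out from 6: exhaustive silylation (TBSCl, imidazole, DMF) to 1,3,5-tris(tert-butyldimethylsilyloxy)benzene F7, then removal of one silyl group with one equivalent of KOH in EtOH–THF at 0 °C. The first cleavage leaves a phenoxide whose charge makes the ring a much poorer leaving group for a second cleavage, so the reaction should stop at 7, where the route is rejoined.

## Further compounds

F1 | step 6 | racemic 2,4-cis-4-ethoxy-4'-(3-methylbut-2-enyloxy)-5,7,3'-tris(tert-butyldimethylsilyloxy)flavan | CC(C)=CCOc1ccc(C2CC(OCC)c3c(O[Si](C)(C)C(C)(C)C)cc(O[Si](C)(C)C(C)(C)C)cc3O2)cc1O[Si](C)(C)C(C)(C)C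
F2 | step 6 | racemic 4'-(3-methylbut-2-enyloxy)-5,7,3'-tris(tert-butyldimethylsilyloxy)flavan-4-ol | CC(C)=CCOc1ccc(C2CC(O)c3c(O[Si](C)(C)C(C)(C)C)cc(O[Si](C)(C)C(C)(C)C)cc3O2)cc1O[Si](C)(C)C(C)(C)C
F3 | step 6 | racemic 4'-(3-methylbut-2-enyloxy)-5,7,3'-tris(tert-butyldimethylsilyloxy)flavanone | CC(C)=CCOc1ccc(C2CC(=O)c3c(O[Si](C)(C)C(C)(C)C)cc(O[Si](C)(C)C(C)(C)C)cc3O2)cc1O[Si](C)(C)C(C)(C)C
F4 | step 6 | (2R,4R)-4'-(3-methylbut-2-enyloxy)-5,7,3'-tris(tert-butyldimethylsilyloxy)flavan-4-ol (2,4-cis) | CC(C)=CCOc1ccc([C@H]2C[C@@H](O)c3c(O[Si](C)(C)C(C)(C)C)cc(O[Si](C)(C)C(C)(C)C)cc3O2)cc1O[Si](C)(C)C(C)(C)C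
F5 | step 5 | racemic chloro[3-(tert-butyldimethylsilyloxy)-4-(3-methylbut-2-enyloxy)phenyl]methyl pivalate | CC(C)=CCOc1ccc(C(Cl)OC(=O)C(C)(C)C)cc1O[Si](C)(C)C(C)(C)C
F6 | step 5 | racemic [3,5-bis(tert-butyldimethylsilyloxy)phenoxy][3-(tert-butyldimethylsilyloxy)-4-(3-methylbut-2-enyloxy)phenyl]methyl pivalate | CC(C)=CCOc1ccc(C(OC(=O)C(C)(C)C)Oc2cc(O[Si](C)(C)C(C)(C)C)cc(O[Si](C)(C)C(C)(C)C)c2)cc1O[Si](C)(C)C(C)(C)C
F0 | step 7 | none | none
F7 | step 4 | 1,3,5-tris(tert-butyldimethylsilyloxy)benzene | CC(C)(C)[Si](C)(C)Oc1cc(O[Si](C)(C)C(C)(C)C)cc(O[Si](C)(C)C(C)(C)C)c1
A1 | alternative 1 | racemic 4,6-diacetoxy-2-[3-acetoxy-4-(3-methylbut-2-enyloxy)phenyl]benzofuran-3(2H)-one | CC(C)=CCOc1ccc(C2Oc3cc(OC(C)=O)cc(OC(C)=O)c3C2=O)cc1OC(C)=O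
A2 | alternative 1 | ethyl diazoacetate | CCOC(=O)C=[N+]=[N-]
A3 | alternative 1 | (2S)-2,3-trans-3-ethoxycarbonyl-5,7,3'-tri-O-acetyl-4'-(3-methylbut-2-enyloxy)flavanone | CC(C)=CCOc1ccc([C@@H]2[C@@H](C(=O)OCC)C(=O)c3c(OC(C)=O)cc(OC(C)=O)cc3O2)cc1OC(C)=O
A4 | alternative 2 | (S)-5-bromo-2-[3-(tert-butyldimethylsilyloxy)-4-(3-methylbut-2-enyloxy)phenyl]-2,3-dihydro-4H-pyran-4-one | CC(C)=CCOc1ccc([C@@H]2CC(=O)C(Br)=CO2)cc1O[Si](C)(C)C(C)(C)C
A5 | alternative 2 | 1-methoxy-1,3-bis(trimethylsilyloxy)buta-1,3-diene (Chan's diene) | COC(O[Si](C)(C)C)=CC(=C)O[Si](C)(C)C
A6 | alternative 2 | (2S)-3'-O-tert-butyldimethylsilyl ether of Monotesone A | CC(C)=CCOc1ccc([C@@H]2CC(=O)c3c(O)cc(O)cc3O2)cc1O[Si](C)(C)C(C)(C)C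
A7 | alternative 3 | 2-(dimethoxymethyl)-3,5-bis(tert-butyldimethylsilyloxy)phenol | COC(OC)c1c(O)cc(O[Si](C)(C)C(C)(C)C)cc1O[Si](C)(C)C(C)(C)C
A8 | alternative 3 | 6-(methoxymethylene)-3,5-bis(tert-butyldimethylsilyloxy)cyclohexa-2,4-dien-1-one (ortho-quinone methide) | COC=C1C(=O)C=C(O[Si](C)(C)C(C)(C)C)C=C1O[Si](C)(C)C(C)(C)C
A9 | alternative 3 | 1-benzyloxy-2-(tert-butyldimethylsilyloxy)-4-vinylbenzene | C=Cc1ccc(OCc2ccccc2)c(O[Si](C)(C)C(C)(C)C)c1
A10 | alternative 3 | (2S,4S)-4-methoxy-4'-benzyloxy-5,7,3'-tris(tert-butyldimethylsilyloxy)flavan (2,4-cis) | c1ccc(COc2ccc([C@@H]3C[C@H](OC)c4c(O[Si](C)(C)C(C)(C)C)cc(O[Si](C)(C)C(C)(C)C)cc4O3)cc2O[Si](C)(C)C(C)(C)C)cc1
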